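Everything rests on removing C7 from ring B: cutting C6–C7 and C7–C8 (and the C3 ester) turns ring B (C5, C6, C7, C8, C9, C10) into the cyclopentenone C5–C6–C8–C9–C10, which a Pauson–Khand reaction of a 1,7-enyne delivers with C3–O, C4–CH3 and quaternary C5 in place. The key step exploits that C7 is the only ring-B atom missing there and must carry oxygen: dibromocarbene adds to C6=C8 of the kinetic silyl dienol ether, and cyclopropane opening inserts C7 bearing bromine, forming both bonds and the cross-conjugated dienone at once. The precursor is the 3-silyloxy-4,5-dimethyl hydrindadiene with a trimethylsilyloxy group on C8.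

Key step: step 7

Remarks on the chemistry
- Numbering: ring A = C1, C2, C3, C4, C5, C10; ring B = C5, C6, C7, C8, C9, C10; side-chain atoms are primed.
- Structure check: the target is (3S,4R,5S,6′R), with 3-O, 4-CH3 and 5-CH3 all cis. The key-step precursor and product agree with this and need no change of configuration. Only the CIP label at C5 changes (R in 7 and 14, S elsewhere) with no change in space. The carbene adduct keeps C9=C10, so it is a bicyclo[3.1.0]hexene, not a hexane.
- Assumption: (R)-TRIP directs the boronate to the Re face of the aldehyde, as with other aldehydes; if not, its antipode is used.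
- Design choice: the C7 oxygen is installed before the side chain is attached (one step more), so that no allylic ester and no dienoate ever meets palladium(0) or the oxidant.

**Boronate and core**

Step 1
Reactants: 1 (E)-2-methylbut-2-en-1-ol
Product: 2 (E)-2-methylbut-2-enyl pinacol boronate
Conditions: [Pd(MeCN)4](BF4)2 (5 mol%), B2pin2, DMSO/MeOH, 40 °C
Reagents that add atoms: bis(pinacolato)diboron CC1(C)OB(OC1(C)C)B1OC(C)(C)C(C)(C)O1
Why: Palladium-catalysed allylic C–OH borylation through an η3-allylpalladium intermediate puts boron on the unsubstituted terminus, and the syn-allyl complex formed from the (E)-alcohol should react faster than it isomerises, so the (E)-geometry that later fixes the C3/C4 relationship is kept.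

Step 2
Reactants: 3 pent-4-yn-1-ol
Product: 4 pent-4-ynal
Conditions: (COCl)2, DMSO, CH2Cl2, −78 °C; Et3N, −78 °C → rt; distilled
Reagents that add atoms: none
Why: Swern oxidation stops at the aldehyde and leaves the terminal alkyne untouched, and the volatile product is distilled and used at once.

Step 3
Reactants: 4 pent-4-ynal; 2 (E)-2-methylbut-2-enyl pinacol boronate
Product: 5 (3R,4S)-2,3-dimethyloct-1-en-7-yn-4-ol
Conditions: (R)-TRIP (5 mol%), toluene, −30 °C; aq. NaHCO3
Reagents that add atoms: none
Why: Chiral phosphoric acid-catalysed allylboration through a closed chair (Zimmerman–Traxler) transition state, in which the (E)-boronate gives the anti pair and the catalyst exposes the aldehyde Re face, sets both centres (carbinol S, methyl-bearing carbon R; C3 and C4 of the core) in one step, the borate being hydrolysed on work-up.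

Step 4
Reactants: 5 (3R,4S)-2,3-dimethyloct-1-en-7-yn-4-ol
Product: 6 TBS ether of 5
Conditions: TBSOTf, 2,6-lutidine, CH2Cl2, −78 → 0 °C
Reagents that add atoms: tert-butyldimethylsilyl triflate CC(C)(C)[Si](C)(C)OS(=O)(=O)C(F)(F)F
Why: Silyl triflate silylation of the hindered secondary alcohol gives an ether that survives the amide base, the carbene and the quinone of the later steps.

Step 5
Reactants: 6 TBS ether of 5
Product: 7 (3S,4R,5R)-3-silyloxy-4,5-dimethyl hydrindenone
Conditions: Co2(CO)8 (10 mol%), tetramethylthiourea (60 mol%), CO (1 atm), toluene, 70 °C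
Reagents that add atoms: carbon monoxide [C-]#[O+]
Why: Cobalt-catalysed intramolecular Pauson–Khand [2+2+1] cycloaddition of the 1,7-enyne with CO builds ring A and the cyclopentenone, and C5 is set in the alkene insertion, where a chair-like transition state with the C4 methyl pseudo-equatorial, away from the cobalt that bonds to C6, should place the C5 methyl cis to it (the axial C3 silyloxy group works against this, which makes facial selectivity the weak point).

Step 6
Reactants: 7 (3S,4R,5R)-3-silyloxy-4,5-dimethyl hydrindenone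
Product: 9 kinetic trimethylsilyl dienol ether (key-step precursor), via lithium dienolate 8 (not isolated)
Conditions: LDA (1.1 equiv), THF, −78 °C; TMSCl, −78 → 0 °C; pentane, filtration, no aqueous work-up
Reagents that add atoms: chlorotrimethylsilane C[Si](C)(C)Cl; lithium diisopropylamide CC(C)[N-]C(C)C.[Li+] (lithium of 8 only)
Why: Kinetic deprotonation at C6, the only α′ position (C1 is a γ position and is left alone at −78 °C), gives the cross-conjugated lithium dienolate, and O-silylation fixes it as the 8-silyloxy-6(8),9(10)-diene with no stereocentre involved.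

Step 7
Reactants: 9 kinetic trimethylsilyl dienol ether; 10 bromoform
Product: 12 (3S,4R,5S)-7-bromo-3-silyloxy-4,5-dimethyl cross-conjugated dienone, via dibromocyclopropane adduct 11 (not isolated)
Conditions: CHBr3 (slow addition), KOtBu, pentane, −30 °C → rt
Reagents that add atoms: none
Why: Dibromocarbene, released from bromoform by α-elimination, adds in a concerted cheletropic [2+1] step to C6=C8, the only alkene of 9 that receives the oxygen lone pair directly, to give the 7,7-dibromo-8-silyloxy-bicyclo[3.1.0]hex-2-ene unit of 11. Its C6–C8 bond then opens in a thermal two-electron disrotatory cyclopropyl-to-allyl process, pushed by the C8 oxygen as the endo bromide leaves, and bromide takes the trimethylsilyl group from the oxocarbenium ion to leave C8=O and C6=C7–Br. The closest known reaction type is the dihalocarbene ring enlargement of cyclic silyl enol ethers to 2-halo-enones. Ring B is not closed by a cyclisation but arises by one-carbon enlargement of the five-membered ring through this electrocyclic opening, which forms C6–C7 and C7–C8 in the same operation. No stereocentre is created in the product (the two cyclopropane centres are transient), and C3, C4 and C5 are untouched. The step needs chemoselectivity for C6=C8 over C9=C10, secured by the silyloxy group on C8, and the position of that enol ether is secured in step 6 because C6 is the only α′ carbon.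

Step 8
Reactants: 12 7-bromo cross-conjugated dienone
Product: 13 (3S,4R,5S)-7-bromo-3-silyloxy-4,5-dimethyl 1,6,9-trien-8-one
Conditions: chloranil (2.5 equiv), sec-amyl alcohol, reflux
Reagents that add atoms: none
Why: Quinone dehydrogenation of a cross-conjugated dienone, in which enolisation towards C1 gives the extended dienol, chloranil abstracts hydride from C2 (the only position that leads to a conjugated product) and loss of the O–H proton gives C1=C2–C10=C9–C8=O, with C3 kept as its silyl ether so that the new allylic centre cannot be oxidised.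

Step 9
Reactants: 13 bromotrienone
Product: 15 7-hydroxy trienone (diosphenol) with C3–OTBS, via alkenyl pinacol boronate 14 (not isolated)
Conditions: Pd(dppf)Cl2·CH2Cl2 (5 mol%), B2pin2, KOAc, 1,4-dioxane, 80 °C; then anhydrous Me3NO, THF, 0 °C → rt; aq. NH4Cl
Reagents that add atoms: trimethylamine N-oxide C[N+](C)(C)[O-] (the C7 oxygen of 15); bis(pinacolato)diboron CC1(C)OB(OC1(C)C)B1OC(C)(C)C(C)(C)O1 (boryl group of 14 only)
Why: Miyaura borylation of the activated C7–Br bond followed by amine N-oxide oxidation of the C–B bond (1,2-shift of C7 from boron to oxygen, then hydrolysis) gives the enol, which stays as the conjugated diosphenol; the boronate is not isolated to limit protodeboronation, the peroxide-free oxidant avoids epoxidation or cleavage of the trienone, and the allylic C3 silyl ether cannot be ionised by palladium(0).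

Step 10
Reactants: 15 7-hydroxy trienone with C3–OTBS
Product: 16 (3S,4R,5S)-3,7-dihydroxy trienone
Conditions: HF·pyridine, pyridine, THF, 0 °C → rt
Reagents that add atoms: none
Why: Buffered fluoride cleavage of the Si–O bond frees the C3 alcohol without base, so the vinylogously acidic C3–H and the trienone are not disturbed.

Step 11
Reactants: 16 3,7-dihydroxy trienone
Product: 17 7-silyloxy trienone with free C3–OH
Conditions: TBSCl (1.1 equiv), imidazole, CH2Cl2, −20 → 0 °C
Reagents that add atoms: tert-butyldimethylsilyl chloride CC(C)(C)[Si](C)(C)Cl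
Why: Chemoselective silylation, because the acidic enol O–H reacts with the silyl chloride far faster than the hindered secondary C3 alcohol next to the C4 methyl, leaves C3–OH as the only site for acylation.

**Side-chain acid**

Step 12
Reactants: 18 (R)-4-benzyloxazolidin-2-one; 19 butanoyl chloride
Product: 20 (R)-4-benzyl-3-butanoyloxazolidin-2-one
Conditions: Et3N, DMAP (10 mol%), CH2Cl2, 0 °C → rt
Reagents that add atoms: none
Why: DMAP-catalysed N-acylation of the oxazolidinone gives the imide that carries the chiral auxiliary.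

Step 13
Reactants: 20 (R)-4-benzyl-3-butanoyloxazolidin-2-one
Product: 22 (R)-4-benzyl-3-[(S)-2-(hydroxymethyl)butanoyl]oxazolidin-2-one, via titanium enolate 21 (not isolated)
Conditions: TiCl4, i-Pr2NEt, CH2Cl2, 0 °C; then 1,3,5-trioxane, TiCl4, 0 °C
Reagents that add atoms: 1,3,5-trioxane C1OCOCO1 (the CH2O unit); titanium tetrachloride Cl[Ti](Cl)(Cl)Cl (titanium of 21 only)
Why: Aldol-type hydroxymethylation of the chelated (Z)-titanium enolate with formaldehyde released from trioxane occurs on the face opposite the benzyl group of the auxiliary and sets the (S)-centre that becomes C6′.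

Step 14
Reactants: 22 hydroxymethyl imide
Product: 23 silyloxymethyl imide
Conditions: TBSCl, imidazole, DMF, rt
Reagents that add atoms: tert-butyldimethylsilyl chloride CC(C)(C)[Si](C)(C)Cl
Why: Standard silylation of the primary alcohol gives an ether that lasts until the final fluoride step.

Step 15
Reactants: 23 silyloxymethyl imide
Product: 24 (R)-2-{[(tert-butyldimethylsilyl)oxy]methyl}butan-1-ol
Conditions: LiBH4, MeOH (1 equiv), THF, 0 °C
Reagents that add atoms: none
Why: Reductive cleavage of the imide by borohydride attack on the exocyclic carbonyl gives the primary alcohol and returns the auxiliary without touching the stereocentre.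

Step 16
Reactants: 24 (R)-2-{[(tert-butyldimethylsilyl)oxy]methyl}butan-1-ol
Product: 25 (S)-2-{[(tert-butyldimethylsilyl)oxy]methyl}butanal
Conditions: Dess–Martin periodinane, CH2Cl2, 0 °C → rt; used without storage
Reagents that add atoms: none
Why: Dess–Martin oxidation under non-basic conditions gives the α-branched aldehyde without epimerisation or β-elimination of the silyloxy group.

Step 17
Reactants: 25 (S)-2-{[(tert-butyldimethylsilyl)oxy]methyl}butanal; 26 triethyl 4-phosphonocrotonate
Product: 27 ethyl (2E,4E,6R)-6-{[(tert-butyldimethylsilyl)oxy]methyl}octa-2,4-dienoate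
Conditions: LiHMDS (slightly less than 26), THF, −78 → 0 °C
Reagents that add atoms: none
Why: Vinylogous Horner–Wadsworth–Emmons olefination with the stabilised phosphonate anion forms the (4E)-alkene, keeps the (2E)-alkene, and is too weakly basic at −78 °C to epimerise the aldehyde.

Step 18
Reactants: 27 ethyl dienoate
Product: 28 (2E,4E,6R)-6-{[(tert-butyldimethylsilyl)oxy]methyl}octa-2,4-dienoic acid
Conditions: LiOH·H2O, THF/MeOH/H2O, rt; 1 M HCl to pH 4
Reagents that add atoms: lithium hydroxide [Li+].[OH-]
Why: Saponification of the ethyl ester leaves the primary silyl ether and the diene geometry intact, and acidification only to pH 4 avoids desilylation.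

**Coupling and release**

Step 19
Reactants: 17 7-silyloxy trienone with free C3–OH; 28 silyl-protected dienoic acid
Product: 29 bis-silyl septeremophilane E
Conditions: EDC·HCl, DMAP (0.3 equiv), CH2Cl2, 0 °C → rt
Reagents that add atoms: none
Why: Steglich esterification (carbodiimide activation and acyl transfer through the acylpyridinium ion) acylates the only free hydroxyl with retention at C3, and the side chain enters after the palladium step.

Step 20
Reactants: 29 bis-silyl septeremophilane E
Product: 30 septeremophilane E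
Conditions: HF·pyridine, pyridine, THF, 0 °C → rt
Reagents that add atoms: none
Why: Buffered fluoride cleaves the enol silyl ether and the primary silyl ether in one operation under non-basic conditions that leave the dienoate ester, the trienone and all four stereocentres intact.

**Compound list**

1 | (E)-2-methylbut-2-en-1-ol | C/C=C(\C)CO | starting material
2 | (E)-4,4,5,5-tetramethyl-2-(2-methylbut-2-en-1-yl)-1,3,2-dioxaborolane | C/C=C(\C)CB1OC(C)(C)C(C)(C)O1 | intermediate
3 | pent-4-yn-1-ol | C#CCCCO | starting material
4 | pent-4-ynal | C#CCCC=O | intermediate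
5 | (3R,4S)-2,3-dimethyloct-1-en-7-yn-4-ol | C#CCC[C@H](O)[C@H](C)C(C)=C | intermediate
6 | tert-butyl{[(3R,4S)-2,3-dimethyloct-1-en-7-yn-4-yl]oxy}dimethylsilane | C#CCC[C@H](O[Si](C)(C)C(C)(C)C)[C@H](C)C(C)=C | intermediate
7 | (6S,7R,7aR)-6-[(tert-butyldimethylsilyl)oxy]-7,7a-dimethyl-1,4,5,6,7,7a-hexahydro-2H-inden-2-one (core 3S,4R,5R) | CC(C)(C)[Si](C)(C)O[C@H]1CCC2=CC(=O)C[C@]2(C)[C@H]1C | intermediate
8 | lithium cross-conjugated dienolate of 7 (O–Li on C8, C6=C8, C9=C10) | CC(C)(C)[Si](C)(C)O[C@H]1CCC2=CC(O[Li])=C[C@]2(C)[C@H]1C | intermediate (not isolated)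
9 | (3S,4R,5S)-3-(tert-butyldimethylsilyloxy)-8-(trimethylsilyloxy)-4,5-dimethyl hydrinda-6(8),9(10)-diene, the key-step precursor | CC(C)(C)[Si](C)(C)O[C@H]1CCC2=CC(O[Si](C)(C)C)=C[C@]2(C)[C@H]1C | intermediate
10 | bromoform | BrC(Br)Br | starting material
11 | 7,7-dibromo-8-(trimethylsilyloxy)cyclopropane adduct of 9 (C6–C7–C8 three-membered ring, C9=C10 retained) | CC(C)(C)[Si](C)(C)O[C@H]1CCC2=CC3(O[Si](C)(C)C)C([C@]2(C)[C@H]1C)C3(Br)Br | intermediate (not isolated)
12 | (4aS,5R,6S)-3-bromo-6-[(tert-butyldimethylsilyl)oxy]-4a,5-dimethyl-5,6,7,8-tetrahydronaphthalen-2(4aH)-one (core 3S,4R,5S; C6=C7–Br, C8=O, C9=C10) | CC(C)(C)[Si](C)(C)O[C@H]1CCC2=CC(=O)C(Br)=C[C@]2(C)[C@H]1C | intermediate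
13 | (4aS,5R,6S)-3-bromo-6-[(tert-butyldimethylsilyl)oxy]-4a,5-dimethyl-5,6-dihydronaphthalen-2(4aH)-one | CC(C)(C)[Si](C)(C)O[C@H]1C=CC2=CC(=O)C(Br)=C[C@]2(C)[C@H]1C | intermediate
14 | C7 pinacol boronate of 13 (Bpin in place of Br) | CC(C)(C)[Si](C)(C)O[C@H]1C=CC2=CC(=O)C(B3OC(C)(C)C(C)(C)O3)=C[C@]2(C)[C@H]1C | intermediate (not isolated)
15 | (4aS,5R,6S)-6-[(tert-butyldimethylsilyl)oxy]-3-hydroxy-4a,5-dimethyl-5,6-dihydronaphthalen-2(4aH)-one | CC(C)(C)[Si](C)(C)O[C@H]1C=CC2=CC(=O)C(O)=C[C@]2(C)[C@H]1C | intermediate
16 | (4aS,5R,6S)-3,6-dihydroxy-4a,5-dimethyl-5,6-dihydronaphthalen-2(4aH)-one | O[C@H]1C=CC2=CC(=O)C(O)=C[C@]2(C)[C@H]1C | intermediate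
17 | (4aS,5R,6S)-3-[(tert-butyldimethylsilyl)oxy]-6-hydroxy-4a,5-dimethyl-5,6-dihydronaphthalen-2(4aH)-one | O[C@H]1C=CC2=CC(=O)C(O[Si](C)(C)C(C)(C)C)=C[C@]2(C)[C@H]1C | intermediate
18 | (R)-4-benzyloxazolidin-2-one | O=C1N[C@H](Cc2ccccc2)CO1 | starting material
19 | butanoyl chloride | CCCC(Cl)=O | starting material
20 | (R)-4-benzyl-3-butanoyloxazolidin-2-one | CCCC(=O)N1[C@H](Cc2ccccc2)COC1=O | intermediate
21 | trichlorotitanium (Z)-enolate of 20 | CC/C=C(\O[Ti](Cl)(Cl)Cl)N1[C@H](Cc2ccccc2)COC1=O | intermediate (not isolated)
22 | (R)-4-benzyl-3-[(S)-2-(hydroxymethyl)butanoyl]oxazolidin-2-one | CC[C@H](C(=O)N1[C@H](Cc2ccccc2)COC1=O)CO | intermediate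
23 | (R)-4-benzyl-3-[(S)-2-{[(tert-butyldimethylsilyl)oxy]methyl}butanoyl]oxazolidin-2-one | CC[C@H](C(=O)N1[C@H](Cc2ccccc2)COC1=O)CO[Si](C)(C)C(C)(C)C | intermediate
24 | (R)-2-{[(tert-butyldimethylsilyl)oxy]methyl}butan-1-ol | CC[C@H](CO)CO[Si](C)(C)C(C)(C)C | intermediate
25 | (S)-2-{[(tert-butyldimethylsilyl)oxy]methyl}butanal | CC[C@H](C=O)CO[Si](C)(C)C(C)(C)C | intermediate
26 | ethyl (E)-4-(diethoxyphosphoryl)but-2-enoate (triethyl 4-phosphonocrotonate) | CCOC(=O)/C=C/CP(=O)(OCC)OCC | starting material
27 | ethyl (2E,4E,6R)-6-{[(tert-butyldimethylsilyl)oxy]methyl}octa-2,4-dienoate | CC[C@H](/C=C/C=C/C(=O)OCC)CO[Si](C)(C)C(C)(C)C | intermediate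
28 | (2E,4E,6R)-6-{[(tert-butyldimethylsilyl)oxy]methyl}octa-2,4-dienoic acid | CC[C@H](/C=C/C=C/C(=O)O)CO[Si](C)(C)C(C)(C)C | intermediate
29 | C3 ester of 17 with 28 (septeremophilane E with TBS on the C7 enol oxygen and on the side-chain primary oxygen) | CC[C@H](/C=C/C=C/C(=O)O[C@H]1C=CC2=CC(=O)C(O[Si](C)(C)C(C)(C)C)=C[C@]2(C)[C@H]1C)CO[Si](C)(C)C(C)(C)C | intermediate
30 | septeremophilane E | CC[C@H](/C=C/C=C/C(=O)O[C@H]1C=CC2=CC(=O)C(O)=C[C@]2(C)[C@H]1C)CO | target

**Step count and risk**

Total step count: 20 (1 for the boronate, 10 for the core, 7 for the acid, 2 for coupling and release).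
Longest linear sequence: 12 steps, from 3 to 30 (steps 2–11, 19, 20).

Steps most likely to fail:

1. Step 5. The alkene may insert from the wrong face at C5, because the transition state that leads to 7 must carry the C3 silyloxy group axial and syn to the incoming C5 methyl. The fallback sets out from 5 and returns at 7. Mitsunobu inversion of 5 (4-nitrobenzoic acid, PPh3, DIAD) gives the inverted 4-nitrobenzoate F1, and methanolysis (K2CO3, MeOH) gives the syn alcohol F2. The same cobalt-catalysed cyclocarbonylation of F2, in which C3–OH, the C4 methyl and C6 can all sit equatorial, should give the 3-epi hydroxy enone F3 with the C4 and C5 methyls cis. Dess–Martin oxidation gives the dione F4. L-Selectride at −78 °C attacks the saturated C3 ketone from the equatorial side (axial approach is blocked by the axial C5 methyl) and gives the all-cis hydroxy enone F5, which TBSOTf and 2,6-lutidine convert into 7.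

2. Step 7. The trimethylsilyl group may be lost to alkoxide before the carbene arrives, the carbene may add to C9=C10, or the silyloxy-cyclopentadiene may dimerise. The fallback sets out from 9 and returns at 15; it separates carbon insertion from halogenation. Simmons–Smith cyclopropanation (Et2Zn, CH2I2) of the enol ether alkene gives the silyloxycyclopropane F6. FeCl3 in DMF opens the C6–C8 bond oxidatively to the β-chloro ketone F7, and NaOAc in methanol eliminates HCl to the halogen-free dienone F8 (Saegusa–Ito one-carbon ring enlargement). Iodine and pyridine then iodinate C7 through amine addition at the β-carbon C6 and give the iododienone F9. Chloranil as in step 8 gives the iodotrienone F10, which is borylated and oxidised under the conditions of step 9 to 15.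

3. Step 8. Enolisation towards C1 may be too slow at a temperature the bromodienone and the silyl ether tolerate, so that decomposition or dienone–phenol-type rearrangement competes with hydride abstraction. The fallback sets out from 12 and returns at 13. Soft enolisation towards C1 (TBSOTf, Et3N, CH2Cl2, 0 °C) gives the extended silyl trienol ether F11. DDQ (2,6-lutidine, CH2Cl2, 0 °C) abstracts hydride from C2 of this electron-rich triene at low temperature, the silyl group leaves the oxocarbenium ion, and 13 results.

Further compounds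
F1 | step 5 | (3R,4R)-2,3-dimethyloct-1-en-7-yn-4-yl 4-nitrobenzoate | C#CCC[C@@H](OC(=O)c1ccc(cc1)[N+](=O)[O-])[C@H](C)C(C)=C
F2 | step 5 | (3R,4R)-2,3-dimethyloct-1-en-7-yn-4-ol | C#CCC[C@@H](O)[C@H](C)C(C)=C
F3 | step 5 | (6R,7R,7aR)-6-hydroxy-7,7a-dimethyl-1,4,5,6,7,7a-hexahydro-2H-inden-2-one | O[C@@H]1CCC2=CC(=O)C[C@]2(C)[C@H]1C
F4 | step 5 | (7R,7aR)-7,7a-dimethyl-4,5,7,7a-tetrahydro-1H-indene-2,6-dione | O=C1CCC2=CC(=O)C[C@]2(C)[C@H]1C
F5 | step 5 | (6S,7R,7aR)-6-hydroxy-7,7a-dimethyl-1,4,5,6,7,7a-hexahydro-2H-inden-2-one | O[C@H]1CCC2=CC(=O)C[C@]2(C)[C@H]1C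
F6 | step 7 | 8-(trimethylsilyloxy)cyclopropane adduct of 9 (C6–C7H2–C8 three-membered ring) | CC(C)(C)[Si](C)(C)O[C@H]1CCC2=CC3(O[Si](C)(C)C)C([C@]2(C)[C@H]1C)C3
F7 | step 7 | 6-chloro-3-silyloxy-4,5-dimethyl 9-en-8-one (β-chloro ketone) | CC(C)(C)[Si](C)(C)O[C@H]1CCC2=CC(=O)CC(Cl)[C@]2(C)[C@H]1C
F8 | step 7 | (4aR,5R,6S)-6-[(tert-butyldimethylsilyl)oxy]-4a,5-dimethyl-5,6,7,8-tetrahydronaphthalen-2(4aH)-one | CC(C)(C)[Si](C)(C)O[C@H]1CCC2=CC(=O)C=C[C@]2(C)[C@H]1C
F9 | step 7 | (4aS,5R,6S)-6-[(tert-butyldimethylsilyl)oxy]-3-iodo-4a,5-dimethyl-5,6,7,8-tetrahydronaphthalen-2(4aH)-one | CC(C)(C)[Si](C)(C)O[C@H]1CCC2=CC(=O)C(I)=C[C@]2(C)[C@H]1C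
F10 | step 7 | (4aS,5R,6S)-6-[(tert-butyldimethylsilyl)oxy]-3-iodo-4a,5-dimethyl-5,6-dihydronaphthalen-2(4aH)-one | CC(C)(C)[Si](C)(C)O[C@H]1C=CC2=CC(=O)C(I)=C[C@]2(C)[C@H]1C
F11 | step 8 | 7-bromo-3,8-bis(tert-butyldimethylsilyloxy)-4,5-dimethyl 1(10),6,8-triene (extended silyl trienol ether of 12) | CC(C)(C)[Si](C)(C)O[C@H]1CC=C2C=C(O[Si](C)(C)C(C)(C)C)C(Br)=C[C@]2(C)[C@H]1C
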